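## Retrosynthetic overview

1. The coumarin is bought intact (isofraxidin) and attached last, by redox etherification of a neopentyl alcohol, followed by O‑desilylation.
2. That alcohol comes from a trans‑fused thiolane: Raney nickel removes the sulfur, and the two thiolane CH2 groups become the two ring methyl groups.
3. The thiolane and the cyclohexene close together in a catalytic asymmetric intramolecular Diels–Alder reaction of a sulfide‑tethered trienyl enal, which sets all three stereocentres of the target.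
4. The isopropylidene is made afterwards by moving the isopropenyl double bond into conjugation; the ring alkene is then reduced with diimide.
5. The enal is assembled by a one‑flask thia‑Michael/HWE sequence and a Suzuki coupling. Ring order: cyclohexene + thiolane (step 6), thiolane erased (step 9).

Assumption: all numbered inputs, isofraxidin included, are purchased, and the (S)‑oxazaborolidinium catalyst is taken to give the (3aR,4R,5S,7aR) series; if its facial sense is opposite, the (R)‑catalyst is used with nothing else changed.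

## Route

Step 1
Reactants: 1 (E)-2-(3-chloroprop-1-en-1-yl)-4,4,5,5-tetramethyl-1,3,2-dioxaborolane; 2 potassium thioacetate; 3 ethyl 2-(diethoxyphosphoryl)prop-2-enoate; 4 4-{[tert-butyl(dimethyl)silyl]oxy}butanal
Product: 8 ethyl (2Z)-6-{[tert-butyl(dimethyl)silyl]oxy}-2-({[(2E)-3-(4,4,5,5-tetramethyl-1,3,2-dioxaborolan-2-yl)prop-2-en-1-yl]sulfanyl}methyl)hex-2-enoate, via thioacetate 5 (not isolated), via sodium thiolate 6 (not isolated), via phosphonate adduct 7 (not isolated)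
Conditions: 1 + 2, EtOH, 0 °C → rt; NaOEt (1.0 equiv), 0 °C; 3, 0 °C; then 4, 0 °C → rt
Reagents that add atoms: potassium thioacetate (2) CC(=O)[S-].[K+]; ethyl 2-(diethoxyphosphoryl)prop-2-enoate (3) CCOC(=O)C(=C)P(=O)(OCC)OCC; 4-{[tert-butyl(dimethyl)silyl]oxy}butanal (4) O=CCCCO[Si](C)(C)C(C)(C)C
Why: SN2 thioacetylation of the allylic chloride, ethoxide S‑deacetylation, thia‑Michael addition to the phosphonoacrylate and Horner–Wadsworth–Emmons olefination of the resulting phosphonate carbanion run in one flask; the α‑branched phosphonoacetate gives mainly the isomer with the chain trans to the ester (2Z by CIP), and no stereocentre is formed.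

Step 2
Reactants: 9 2-methylprop-2-enal (methacrolein); 10 iodoform
Product: 11 (1E)-1-iodo-3-methylbuta-1,3-diene
Conditions: CrCl2 (6 equiv), CHI3 (2 equiv), THF, 0 °C
Reagents that add atoms: iodoform (10) IC(I)I
Why: Takai olefination converts the enal into the (E)‑alkenyl iodide; no stereocentre is formed.

Step 3
Reactants: 8 ethyl (2Z)-6-{[tert-butyl(dimethyl)silyl]oxy}-2-({[(2E)-3-(4,4,5,5-tetramethyl-1,3,2-dioxaborolan-2-yl)prop-2-en-1-yl]sulfanyl}methyl)hex-2-enoate; 11 (1E)-1-iodo-3-methylbuta-1,3-diene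
Product: 12 ethyl (2Z)-6-{[tert-butyl(dimethyl)silyl]oxy}-2-({[(2E,4E)-6-methylhepta-2,4,6-trien-1-yl]sulfanyl}methyl)hex-2-enoate
Conditions: Pd(dppf)Cl2 (5 mol %), K3PO4, THF/H2O, rt
Reagents that add atoms: (1E)-1-iodo-3-methylbuta-1,3-diene (11) CC(=C)/C=C/I
Why: Suzuki–Miyaura coupling of the alkenyl boronate with the alkenyl iodide proceeds with retention at both sp2 carbons and gives the (2E,4E)‑triene.

Step 4
Reactants: 12 ethyl (2Z)-6-{[tert-butyl(dimethyl)silyl]oxy}-2-({[(2E,4E)-6-methylhepta-2,4,6-trien-1-yl]sulfanyl}methyl)hex-2-enoate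
Product: 13 (2Z)-6-{[tert-butyl(dimethyl)silyl]oxy}-2-({[(2E,4E)-6-methylhepta-2,4,6-trien-1-yl]sulfanyl}methyl)hex-2-en-1-ol
Conditions: DIBAL-H (2.2 equiv), CH2Cl2, −78 °C; Rochelle salt
Reagents that add atoms: none
Why: DIBAL‑H 1,2‑reduction of the α,β‑unsaturated ester gives the allylic alcohol without touching the alkenes or the thioether.

Step 5
Reactants: 13 (2Z)-6-{[tert-butyl(dimethyl)silyl]oxy}-2-({[(2E,4E)-6-methylhepta-2,4,6-trien-1-yl]sulfanyl}methyl)hex-2-en-1-ol
Product: 14 (2Z)-6-{[tert-butyl(dimethyl)silyl]oxy}-2-({[(2E,4E)-6-methylhepta-2,4,6-trien-1-yl]sulfanyl}methyl)hex-2-enal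
Conditions: MnO2 (15 equiv), CH2Cl2, rt
Reagents that add atoms: none
Why: MnO2 allylic oxidation is selective for the allylic alcohol, spares the thioether and keeps the stable enal geometry (chain trans to CHO).

Step 6
Reactants: 14 (2Z)-6-{[tert-butyl(dimethyl)silyl]oxy}-2-({[(2E,4E)-6-methylhepta-2,4,6-trien-1-yl]sulfanyl}methyl)hex-2-enal
Product: 16 [(3aR,4R,5S,7aR)-4-(3-{[tert-butyl(dimethyl)silyl]oxy}propyl)-5-(prop-1-en-2-yl)-1,4,5,7a-tetrahydro-2-benzothiophen-3a(3H)-yl]methanol, via adduct aldehyde 15 (not isolated)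
Conditions: (S)-o-tolyl-CBS oxazaborolidine·Tf2NH (20 mol %), CH2Cl2 (0.02 M), −78 → −40 °C; then NaBH4, MeOH, −40 → 0 °C
Reagents that add atoms: none
Why: Proposed new method: an oxazaborolidinium‑catalysed intramolecular Diels–Alder reaction whose CH2–S–CH2 tether sits on the α‑carbon of the enal (closest known type: oxazaborolidinium‑catalysed Diels–Alder reactions of α‑substituted enals and of trienals); the boron‑bound enal adds to the (E,E)‑diene with CHO endo and the tether exo, so the thiolane is trans‑fused and CHO is syn to C7a–CH2S, the dienophile geometry puts the side chain syn to C3a–CH2S, the catalyst picks the face, and NaBH4 reduces the aldehyde in the same flask.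

Step 7
Reactants: 16 [(3aR,4R,5S,7aR)-4-(3-{[tert-butyl(dimethyl)silyl]oxy}propyl)-5-(prop-1-en-2-yl)-1,4,5,7a-tetrahydro-2-benzothiophen-3a(3H)-yl]methanol
Product: 17 [(3aR,4R,7aR)-4-(3-{[tert-butyl(dimethyl)silyl]oxy}propyl)-5-(propan-2-ylidene)-1,4,5,7a-tetrahydro-2-benzothiophen-3a(3H)-yl]methanol
Conditions: Co(salen-tBu,tBu)Cl (5 mol %), PhSiH3 (6 mol %), benzene, rt
Reagents that add atoms: none
Why: Metal‑hydride hydrogen‑atom‑transfer alkene isomerisation: H• adds to the 1,1‑disubstituted alkene and the tertiary radical loses the allylic H‑5, giving the conjugated tetrasubstituted isopropylidene and erasing C5, while C3a, C4 and C7a are untouched.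

Step 8
Reactants: 17 [(3aR,4R,7aR)-4-(3-{[tert-butyl(dimethyl)silyl]oxy}propyl)-5-(propan-2-ylidene)-1,4,5,7a-tetrahydro-2-benzothiophen-3a(3H)-yl]methanol
Product: 18 [(3aR,4R,7aR)-4-(3-{[tert-butyl(dimethyl)silyl]oxy}propyl)-5-(propan-2-ylidene)octahydro-2-benzothiophen-3a-yl]methanol
Conditions: TsNHNH2, NaOAc, DME/H2O, 85 °C
Reagents that add atoms: none
Why: Diimide reduction saturates the cis‑disubstituted ring alkene, leaves the tetrasubstituted exocyclic alkene alone, is not poisoned by sulfur, and changes no stereocentre.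

Step 9
Reactants: 18 [(3aR,4R,7aR)-4-(3-{[tert-butyl(dimethyl)silyl]oxy}propyl)-5-(propan-2-ylidene)octahydro-2-benzothiophen-3a-yl]methanol
Product: 19 [(1R,2R,6R)-2-(3-{[tert-butyl(dimethyl)silyl]oxy}propyl)-1,6-dimethyl-3-(propan-2-ylidene)cyclohexyl]methanol
Conditions: Raney Ni (W-2, excess), EtOH, 50 °C
Reagents that add atoms: none
Why: Raney‑nickel desulfurisation cleaves both C–S bonds, so the two thiolane CH2 groups become the C1 and C6 methyl groups and the trans ring fusion becomes the trans‑dimethyl relationship; the isolated tetrasubstituted alkene and the silyl ether survive.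

Step 10
Reactants: 19 [(1R,2R,6R)-2-(3-{[tert-butyl(dimethyl)silyl]oxy}propyl)-1,6-dimethyl-3-(propan-2-ylidene)cyclohexyl]methanol; 20 isofraxidin (7-hydroxy-6,8-dimethoxy-2H-chromen-2-one)
Product: 21 7-{[(1R,2R,6R)-2-(3-{[tert-butyl(dimethyl)silyl]oxy}propyl)-1,6-dimethyl-3-(propan-2-ylidene)cyclohexyl]methoxy}-6,8-dimethoxy-2H-chromen-2-one
Conditions: cyanomethylenetributylphosphorane (CMBP, 2 equiv), toluene, 100 °C
Reagents that add atoms: isofraxidin (20) COc1cc2ccc(=O)oc2c(OC)c1O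
Why: Mitsunobu‑type redox etherification with the Tsunoda ylide joins the acidic 7‑OH of isofraxidin to the neopentyl primary alcohol; the carbinol carbon is not stereogenic and has no β‑hydrogen to eliminate.

Step 11
Reactants: 21 7-{[(1R,2R,6R)-2-(3-{[tert-butyl(dimethyl)silyl]oxy}propyl)-1,6-dimethyl-3-(propan-2-ylidene)cyclohexyl]methoxy}-6,8-dimethoxy-2H-chromen-2-one
Product: 22 7-{[(1R,2R,6R)-2-(3-hydroxypropyl)-1,6-dimethyl-3-(propan-2-ylidene)cyclohexyl]methoxy}-6,8-dimethoxy-2H-chromen-2-one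
Conditions: HF·pyridine, THF/pyridine, 0 °C → rt
Reagents that add atoms: none
Why: Fluoride‑mediated desilylation frees the primary alcohol without base, so the coumarin lactone and the tetrasubstituted alkene are untouched.

## Compound list

1 | (E)-2-(3-chloroprop-1-en-1-yl)-4,4,5,5-tetramethyl-1,3,2-dioxaborolane | ClC/C=C/B1OC(C)(C)C(C)(C)O1 | starting material
2 | potassium thioacetate | CC(=O)[S-].[K+] | starting material
3 | ethyl 2-(diethoxyphosphoryl)prop-2-enoate | CCOC(=O)C(=C)P(=O)(OCC)OCC | starting material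
4 | 4-{[tert-butyl(dimethyl)silyl]oxy}butanal | O=CCCCO[Si](C)(C)C(C)(C)C | starting material
5 | S-[(2E)-3-(4,4,5,5-tetramethyl-1,3,2-dioxaborolan-2-yl)prop-2-en-1-yl] ethanethioate | CC(=O)SC/C=C/B1OC(C)(C)C(C)(C)O1 | intermediate
6 | sodium (2E)-3-(4,4,5,5-tetramethyl-1,3,2-dioxaborolan-2-yl)prop-2-ene-1-thiolate | [Na+].[S-]C/C=C/B1OC(C)(C)C(C)(C)O1 | intermediate
7 | ethyl 2-(diethoxyphosphoryl)-3-{[(2E)-3-(4,4,5,5-tetramethyl-1,3,2-dioxaborolan-2-yl)prop-2-en-1-yl]sulfanyl}propanoate | CCOC(=O)C(CSC/C=C/B1OC(C)(C)C(C)(C)O1)P(=O)(OCC)OCC | intermediate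
8 | ethyl (2Z)-6-{[tert-butyl(dimethyl)silyl]oxy}-2-({[(2E)-3-(4,4,5,5-tetramethyl-1,3,2-dioxaborolan-2-yl)prop-2-en-1-yl]sulfanyl}methyl)hex-2-enoate | CCOC(=O)/C(CSC/C=C/B1OC(C)(C)C(C)(C)O1)=C/CCCO[Si](C)(C)C(C)(C)C | intermediate
9 | 2-methylprop-2-enal (methacrolein) | CC(=C)C=O | starting material
10 | iodoform | IC(I)I | starting material
11 | (1E)-1-iodo-3-methylbuta-1,3-diene | CC(=C)/C=C/I | intermediate
12 | ethyl (2Z)-6-{[tert-butyl(dimethyl)silyl]oxy}-2-({[(2E,4E)-6-methylhepta-2,4,6-trien-1-yl]sulfanyl}methyl)hex-2-enoate | CCOC(=O)/C(CSC/C=C/C=C/C(C)=C)=C/CCCO[Si](C)(C)C(C)(C)C | intermediate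
13 | (2Z)-6-{[tert-butyl(dimethyl)silyl]oxy}-2-({[(2E,4E)-6-methylhepta-2,4,6-trien-1-yl]sulfanyl}methyl)hex-2-en-1-ol | OC/C(CSC/C=C/C=C/C(C)=C)=C/CCCO[Si](C)(C)C(C)(C)C | intermediate
14 | (2Z)-6-{[tert-butyl(dimethyl)silyl]oxy}-2-({[(2E,4E)-6-methylhepta-2,4,6-trien-1-yl]sulfanyl}methyl)hex-2-enal | O=C/C(CSC/C=C/C=C/C(C)=C)=C/CCCO[Si](C)(C)C(C)(C)C | intermediate
15 | (3aR,4R,5S,7aR)-4-(3-{[tert-butyl(dimethyl)silyl]oxy}propyl)-5-(prop-1-en-2-yl)-1,4,5,7a-tetrahydro-2-benzothiophene-3a(3H)-carbaldehyde (trans-fused) | O=C[C@]12CSC[C@@H]1C=C[C@H](C(C)=C)[C@H]2CCCO[Si](C)(C)C(C)(C)C | intermediate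
16 | [(3aR,4R,5S,7aR)-4-(3-{[tert-butyl(dimethyl)silyl]oxy}propyl)-5-(prop-1-en-2-yl)-1,4,5,7a-tetrahydro-2-benzothiophen-3a(3H)-yl]methanol | OC[C@]12CSC[C@@H]1C=C[C@H](C(C)=C)[C@H]2CCCO[Si](C)(C)C(C)(C)C | intermediate
17 | [(3aR,4R,7aR)-4-(3-{[tert-butyl(dimethyl)silyl]oxy}propyl)-5-(propan-2-ylidene)-1,4,5,7a-tetrahydro-2-benzothiophen-3a(3H)-yl]methanol | OC[C@]12CSC[C@@H]1C=CC(=C(C)C)[C@H]2CCCO[Si](C)(C)C(C)(C)C | intermediate
18 | [(3aR,4R,7aR)-4-(3-{[tert-butyl(dimethyl)silyl]oxy}propyl)-5-(propan-2-ylidene)octahydro-2-benzothiophen-3a-yl]methanol | OC[C@]12CSC[C@@H]1CCC(=C(C)C)[C@H]2CCCO[Si](C)(C)C(C)(C)C | intermediate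
19 | [(1R,2R,6R)-2-(3-{[tert-butyl(dimethyl)silyl]oxy}propyl)-1,6-dimethyl-3-(propan-2-ylidene)cyclohexyl]methanol | OC[C@]1(C)[C@H](C)CCC(=C(C)C)[C@H]1CCCO[Si](C)(C)C(C)(C)C | intermediate
20 | isofraxidin (7-hydroxy-6,8-dimethoxy-2H-chromen-2-one) | COc1cc2ccc(=O)oc2c(OC)c1O | starting material
21 | 7-{[(1R,2R,6R)-2-(3-{[tert-butyl(dimethyl)silyl]oxy}propyl)-1,6-dimethyl-3-(propan-2-ylidene)cyclohexyl]methoxy}-6,8-dimethoxy-2H-chromen-2-one | COc1cc2ccc(=O)oc2c(OC)c1OC[C@]1(C)[C@H](C)CCC(=C(C)C)[C@H]1CCCO[Si](C)(C)C(C)(C)C | intermediate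
22 | 7-{[(1R,2R,6R)-2-(3-hydroxypropyl)-1,6-dimethyl-3-(propan-2-ylidene)cyclohexyl]methoxy}-6,8-dimethoxy-2H-chromen-2-one (CNP0311605.1) | COc1cc2ccc(=O)oc2c(OC)c1OC[C@]1(C)[C@H](C)CCC(=C(C)C)[C@H]1CCCO | target

## Step count and risks

Total steps: 11. Longest linear sequence: 10 (steps 1, 3–11; step 2 is a one‑step side branch).

The three steps most likely to fail:

Step 6 (the ring‑forming step). The thioether may slow the boron catalyst and lower the ee, and the cis‑fused isomer (CHO exo) may compete. The fallback replaces catalyst control by a covalent auxiliary and an ionic cycloaddition. It sets out from 14: acetalisation with anti-pentane-2,4-diol (the enantiomer that delivers the (3aR,4R,5S,7aR) adduct; PPTS, benzene, Dean–Stark) gives 2-[(1Z)-5-{[tert-butyl(dimethyl)silyl]oxy}-1-({[(2E,4E)-6-methylhepta-2,4,6-trien-1-yl]sulfanyl}methyl)pent-1-en-1-yl]-trans-4,6-dimethyl-1,3-dioxane F1. TMSOTf (cat., CH2Cl2, −78 °C) ionises F1 to a tethered vinyl oxocarbenium ion that closes both rings (Gassman‑type ionic Diels–Alder) to 2-[(3aR,4R,5S,7aR)-4-(3-{[tert-butyl(dimethyl)silyl]oxy}propyl)-5-(prop-1-en-2-yl)-1,4,5,7a-tetrahydro-2-benzothiophen-3a(3H)-yl]-trans-4,6-dimethyl-1,3-dioxane F2. The diastereomers of F2 are separated by chromatography, so enantiopurity no longer depends on the catalyst. Hydrolysis (LiBF4, wet MeCN) returns the route at 15, which is reduced to 16 as in step 6.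

Step 10 (etherification). The alcohol is neopentyl and flanked by two substituted ring carbons, so the Mitsunobu‑type displacement may stall. The fallback separates activation from displacement. It sets out from 19: Tf2O and 2,6‑lutidine (CH2Cl2, −78 °C) give [(1R,2R,6R)-2-(3-{[tert-butyl(dimethyl)silyl]oxy}propyl)-1,6-dimethyl-3-(propan-2-ylidene)cyclohexyl]methyl trifluoromethanesulfonate F3. F3 is displaced by the preformed caesium salt of 20 (Cs2CO3, DMF, 60 °C) and the route is rejoined at 21.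

Step 3 (cross‑coupling). The alkenyl boronate must first survive the ethoxide of step 1, the iododiene 11 is volatile and polymerisable, and the thioether may slow palladium. The fallback builds the triene before sulfur and boron are involved and needs no cross‑coupling. It sets out from 9: a Horner–Wadsworth–Emmons reaction with triethyl 4‑phosphonocrotonate (LiHMDS, THF, −78 → 0 °C) gives ethyl (2E,4E)-6-methylhepta-2,4,6-trienoate F4. DIBAL‑H reduction gives (2E,4E)-6-methylhepta-2,4,6-trien-1-ol F5. A Mitsunobu reaction with thioacetic acid (PPh3, DIAD) gives S-[(2E,4E)-6-methylhepta-2,4,6-trien-1-yl] ethanethioate F6. F6 then enters the one‑flask sequence of step 1 (NaOEt; 3; 4) and gives 12 directly, where the route continues.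

## Further compounds

F1 | step 6 | 2-[(1Z)-5-{[tert-butyl(dimethyl)silyl]oxy}-1-({[(2E,4E)-6-methylhepta-2,4,6-trien-1-yl]sulfanyl}methyl)pent-1-en-1-yl]-trans-4,6-dimethyl-1,3-dioxane (one enantiomer; auxiliary stereochemistry not shown in F1 or F2) | CC1CC(C)OC(O1)/C(CSC/C=C/C=C/C(C)=C)=C/CCCO[Si](C)(C)C(C)(C)C
F2 | step 6 | 2-[(3aR,4R,5S,7aR)-4-(3-{[tert-butyl(dimethyl)silyl]oxy}propyl)-5-(prop-1-en-2-yl)-1,4,5,7a-tetrahydro-2-benzothiophen-3a(3H)-yl]-trans-4,6-dimethyl-1,3-dioxane | CC1CC(C)OC(O1)[C@]12CSC[C@@H]1C=C[C@H](C(C)=C)[C@H]2CCCO[Si](C)(C)C(C)(C)C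
F3 | step 10 | [(1R,2R,6R)-2-(3-{[tert-butyl(dimethyl)silyl]oxy}propyl)-1,6-dimethyl-3-(propan-2-ylidene)cyclohexyl]methyl trifluoromethanesulfonate | FC(F)(F)S(=O)(=O)OC[C@]1(C)[C@H](C)CCC(=C(C)C)[C@H]1CCCO[Si](C)(C)C(C)(C)C
F4 | step 3 | ethyl (2E,4E)-6-methylhepta-2,4,6-trienoate | CCOC(=O)/C=C/C=C/C(C)=C
F5 | step 3 | (2E,4E)-6-methylhepta-2,4,6-trien-1-ol | OC/C=C/C=C/C(C)=C
F6 | step 3 | S-[(2E,4E)-6-methylhepta-2,4,6-trien-1-yl] ethanethioate | CC(=O)SC/C=C/C=C/C(C)=C
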